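The route rests on cutting the bond between the benzylic CH2 (C7) on the 3-methoxy-4,5-dihydroxyphenyl ring (ring A) and the neighbouring methyl-bearing methine C8. Both stereocentres are first built into a secondary alkylboronic acid by two reagent-controlled lithiation–borylation homologations. The key step couples this acid with the ring-A aldehyde through its tosylhydrazone: diazo formation, boron ate complex, stereoretentive 1,2-shift of C8 with loss of N2, and protodeboronation all occur in one flask. It exploits that C7 is benzylic to ring A, which stabilises the diazo carbon and labilises the transient C7–B bond, so the junction emerges as a bare CH2. Hydrogenolysis of three benzyl ethers ends the synthesis.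

Key step: step 7

Remark: lignan numbering is used (C7/C8 on the ring-A side, C7'/C8' on the side of ring B, the 4-hydroxy-3,5-dimethoxyphenyl ring). Ethyl N,N-diisopropylcarbamate, both sparteine enantiomers and 2-(bromomethyl) pinacol boronate are assumed to be purchasable.

Step 1
Reactants: 1 4-bromo-2,6-dimethoxyphenol
Product: 2 2-(benzyloxy)-5-bromo-1,3-dimethoxybenzene
Conditions: BnBr, K2CO3, DMF, 60 °C
Reagents that add atoms: benzyl bromide, BrCc1ccccc1
Why: Williamson ether synthesis, in which the phenoxide of 1 is alkylated by benzyl bromide so that the acidic OH is masked before the organolithium steps by a group that falls off in the final hydrogenolysis.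

Step 2
Reactants: 2 2-(benzyloxy)-5-bromo-1,3-dimethoxybenzene; 3 2-(bromomethyl)-4,4,5,5-tetramethyl-1,3,2-dioxaborolane
Product: 6 2-[4-(benzyloxy)-3,5-dimethoxybenzyl]-4,4,5,5-tetramethyl-1,3,2-dioxaborolane, via aryllithium 4 (not isolated), via bromomethyl ate complex 5 (not isolated)
Conditions: n-BuLi, THF, −78 °C; then 3, −78 °C to rt
Reagents that add atoms: none
Why: Bromine–lithium exchange gives aryllithium 4, which adds to the boron of 3 to form ate complex 5, and a Matteson-type 1,2-aryl shift expels bromide to leave the benzylic boronic ester.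

Step 3
Reactants: 6 2-[4-(benzyloxy)-3,5-dimethoxybenzyl]-4,4,5,5-tetramethyl-1,3,2-dioxaborolane; 7 ethyl N,N-diisopropylcarbamate
Product: 10 2-[(2R)-1-[4-(benzyloxy)-3,5-dimethoxyphenyl]propan-2-yl]-4,4,5,5-tetramethyl-1,3,2-dioxaborolane, via (S)-lithiated carbamate 8 (not isolated), via boronate complex 9 (not isolated)
Conditions: 7, s-BuLi, (−)-sparteine, Et2O, −78 °C; then 6, −78 °C; then MgBr2·OEt2, reflux
Reagents that add atoms: none
Why: Sparteine-mediated asymmetric lithiation–borylation (a reagent-controlled Matteson-type homologation), in which s-BuLi/(−)-sparteine removes the pro-S proton of 7, the (S)-carbenoid 8 is borylated with retention to give 9, and the benzyl group then migrates antiperiplanar to the carbamate with inversion at the carbenoid carbon, so the chiral diamine alone sets the (R)-centre that becomes C8'.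

Step 4
Reactants: 10 2-[(2R)-1-[4-(benzyloxy)-3,5-dimethoxyphenyl]propan-2-yl]-4,4,5,5-tetramethyl-1,3,2-dioxaborolane; 7 ethyl N,N-diisopropylcarbamate
Product: 13 2-[(2S,3R)-4-[4-(benzyloxy)-3,5-dimethoxyphenyl]-3-methylbutan-2-yl]-4,4,5,5-tetramethyl-1,3,2-dioxaborolane, via (R)-lithiated carbamate 11 (not isolated), via boronate complex 12 (not isolated)
Conditions: 7, s-BuLi, (+)-sparteine, Et2O, −78 °C; then 10, −78 °C; then MgBr2·OEt2, reflux
Reagents that add atoms: none
Why: Second asymmetric lithiation–borylation, now with (+)-sparteine, in which the (R)-carbenoid 11 is borylated with retention to 12 and the secondary alkyl group migrates with retention at C8' and inversion at the carbenoid carbon, which sets the (S)-configured C–B centre (the later C8) in the threo relationship under reagent control, while the residual errors of the two homologations should collect mainly in a minor diastereomer that chromatography removes (Horeau-type amplification).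

Step 5
Reactants: 13 2-[(2S,3R)-4-[4-(benzyloxy)-3,5-dimethoxyphenyl]-3-methylbutan-2-yl]-4,4,5,5-tetramethyl-1,3,2-dioxaborolane
Product: 14 [(2S,3R)-4-[4-(benzyloxy)-3,5-dimethoxyphenyl]-3-methylbutan-2-yl]boronic acid
Conditions: NaIO4, NH4OAc, acetone/H2O, rt
Reagents that add atoms: water, O
Why: Oxidative pinacol cleavage, in which the hydrolysis equilibrium of the boronic ester is pulled to the free boronic acid because periodate destroys the released pinacol by glycol cleavage, and neither stereocentre is touched.

Step 6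
Reactants: 15 3,4-dihydroxy-5-methoxybenzaldehyde
Product: 16 3,4-bis(benzyloxy)-5-methoxybenzaldehyde
Conditions: BnBr, K2CO3, DMF, 60 °C
Reagents that add atoms: benzyl bromide, BrCc1ccccc1
Why: Double Williamson ether synthesis masks the catechol, which would otherwise bind the boronic acid and be oxidised under the basic coupling conditions, with the same hydrogenolysable group as on ring B.

Step 7
Reactants: 14 [(2S,3R)-4-[4-(benzyloxy)-3,5-dimethoxyphenyl]-3-methylbutan-2-yl]boronic acid; 16 3,4-bis(benzyloxy)-5-methoxybenzaldehyde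
Product: 20 1,2-bis(benzyloxy)-5-[(2R,3R)-4-[4-(benzyloxy)-3,5-dimethoxyphenyl]-2,3-dimethylbutyl]-3-methoxybenzene, via tosylhydrazone 17 (not isolated), via aryldiazomethane 18 (not isolated), via benzylic boronic acid 19 (not isolated)
Conditions: 16, TsNHNH2, 1,4-dioxane, 80 °C; then 14, K2CO3, 110 °C, argon
Reagents that add atoms: none
Why: This is the Barluenga–Valdés reductive coupling of a tosylhydrazone with a boronic acid, run in its one-pot form from the aldehyde. Condensation gives 17, whose potassium salt loses sulfinate (Bamford–Stevens) and releases aryldiazomethane 18 slowly; the nucleophilic diazo carbon binds the empty orbital on boron of 14, and C8 migrates from boron to C7 as N2 leaves, which forms the C7–C8 bond. As in every 1,2-metallate shift the migrating carbon keeps its configuration, so the (S)-C–B centre becomes (R)-C8 (only the CIP ranking changes), C8' is a spectator and no ring is closed. The new C7 centre of 19 forms as a mixture of epimers, but base-mediated protodeboronation of this benzylic boronic acid turns both into the same CH2, so the mixture converges on one compound. The step needs capture of 18 by boron to outrun azine formation, which the low stationary concentration of 18 and an excess of 16 should secure, and it needs protodeboronation only after the coupling, which is secured because the C–B bond of 14 is not benzylic whereas that of 19 lies next to ring A.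

Step 8
Reactants: 20 1,2-bis(benzyloxy)-5-[(2R,3R)-4-[4-(benzyloxy)-3,5-dimethoxyphenyl]-2,3-dimethylbutyl]-3-methoxybenzene
Product: 21 sauriol B, 5-[(2R,3R)-4-(4-hydroxy-3,5-dimethoxyphenyl)-2,3-dimethylbutyl]-3-methoxybenzene-1,2-diol
Conditions: H2 (1 atm), Pd/C, EtOAc/MeOH, rt
Reagents that add atoms: none
Why: Catalytic hydrogenolysis cleaves the three O-benzyl bonds in one operation, while the saturated chain, the methyl ethers and both stereocentres are inert.

Compound list
1 | 4-bromo-2,6-dimethoxyphenol | COc1cc(Br)cc(OC)c1O | starting material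
2 | 2-(benzyloxy)-5-bromo-1,3-dimethoxybenzene | COc1cc(Br)cc(OC)c1OCc1ccccc1 | intermediate
3 | 2-(bromomethyl)-4,4,5,5-tetramethyl-1,3,2-dioxaborolane | BrCB1OC(C)(C)C(C)(C)O1 | starting material
4 | [4-(benzyloxy)-3,5-dimethoxyphenyl]lithium | [Li]c1cc(OC)c(OCc2ccccc2)c(OC)c1 | intermediate
5 | lithium aryl(bromomethyl) pinacol boronate complex | [Li+].BrC[B-]1(OC(C)(C)C(C)(C)O1)c1cc(OC)c(OCc2ccccc2)c(OC)c1 | intermediate
6 | 2-[4-(benzyloxy)-3,5-dimethoxybenzyl]-4,4,5,5-tetramethyl-1,3,2-dioxaborolane | COc1cc(CB2OC(C)(C)C(C)(C)O2)cc(OC)c1OCc1ccccc1 | intermediate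
7 | ethyl N,N-diisopropylcarbamate | CCOC(=O)N(C(C)C)C(C)C | starting material
8 | (S)-1-lithioethyl N,N-diisopropylcarbamate, (−)-sparteine complex | C[C@H]([Li])OC(=O)N(C(C)C)C(C)C | intermediate
9 | lithium boronate complex of 8 and 6, (S) at the carbamate-bearing carbon | [Li+].C[C@H]([B-]1(Cc2cc(OC)c(OCc3ccccc3)c(OC)c2)OC(C)(C)C(C)(C)O1)OC(=O)N(C(C)C)C(C)C | intermediate
10 | 2-[(2R)-1-[4-(benzyloxy)-3,5-dimethoxyphenyl]propan-2-yl]-4,4,5,5-tetramethyl-1,3,2-dioxaborolane | C[C@H](Cc1cc(OC)c(OCc2ccccc2)c(OC)c1)B1OC(C)(C)C(C)(C)O1 | intermediate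
11 | (R)-1-lithioethyl N,N-diisopropylcarbamate, (+)-sparteine complex | C[C@@H]([Li])OC(=O)N(C(C)C)C(C)C | intermediate
12 | lithium boronate complex of 11 and 10, (R) at the carbamate-bearing carbon, (R) at the migrating carbon | [Li+].C[C@@H]([B-]1([C@H](C)Cc2cc(OC)c(OCc3ccccc3)c(OC)c2)OC(C)(C)C(C)(C)O1)OC(=O)N(C(C)C)C(C)C | intermediate
13 | 2-[(2S,3R)-4-[4-(benzyloxy)-3,5-dimethoxyphenyl]-3-methylbutan-2-yl]-4,4,5,5-tetramethyl-1,3,2-dioxaborolane | CC1(C)OB(OC1(C)C)[C@@H](C)[C@H](C)Cc1cc(OC)c(OCc2ccccc2)c(OC)c1 | intermediate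
14 | [(2S,3R)-4-[4-(benzyloxy)-3,5-dimethoxyphenyl]-3-methylbutan-2-yl]boronic acid | OB(O)[C@@H](C)[C@H](C)Cc1cc(OC)c(OCc2ccccc2)c(OC)c1 | intermediate
15 | 3,4-dihydroxy-5-methoxybenzaldehyde | COc1cc(C=O)cc(O)c1O | starting material
16 | 3,4-bis(benzyloxy)-5-methoxybenzaldehyde | COc1cc(C=O)cc(OCc2ccccc2)c1OCc1ccccc1 | intermediate
17 | (E)-N'-[3,4-bis(benzyloxy)-5-methoxybenzylidene]-4-methylbenzenesulfonohydrazide | COc1cc(/C=N/NS(=O)(=O)c2ccc(C)cc2)cc(OCc2ccccc2)c1OCc1ccccc1 | intermediate
18 | 1,2-bis(benzyloxy)-5-(diazomethyl)-3-methoxybenzene | COc1cc(C=[N+]=[N-])cc(OCc2ccccc2)c1OCc1ccccc1 | intermediate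
19 | [(2R,3R)-1-[3,4-bis(benzyloxy)-5-methoxyphenyl]-4-[4-(benzyloxy)-3,5-dimethoxyphenyl]-2,3-dimethylbutyl]boronic acid, both C1 epimers | COc1cc(C(B(O)O)[C@@H](C)[C@H](C)Cc2cc(OC)c(OCc3ccccc3)c(OC)c2)cc(OCc2ccccc2)c1OCc1ccccc1 | intermediate
20 | 1,2-bis(benzyloxy)-5-[(2R,3R)-4-[4-(benzyloxy)-3,5-dimethoxyphenyl]-2,3-dimethylbutyl]-3-methoxybenzene | COc1cc(C[C@@H](C)[C@H](C)Cc2cc(OC)c(OCc3ccccc3)c(OC)c2)cc(OCc2ccccc2)c1OCc1ccccc1 | intermediate
21 | sauriol B, 5-[(2R,3R)-4-(4-hydroxy-3,5-dimethoxyphenyl)-2,3-dimethylbutyl]-3-methoxybenzene-1,2-diol | COc1cc(C[C@@H](C)[C@H](C)Cc2cc(OC)c(O)c(OC)c2)cc(O)c1O | target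

Total step count: 8. Longest linear sequence: 7 (steps 1, 2, 3, 4, 5, 7, 8).

Steps most likely to fail

Step 7. The hindered, weakly Lewis-acidic secondary boronic acid may capture the diazo compound too slowly. Dimerisation of the diazo compound to the azine and oxidation of the C–B bond would then take over.
- The fallback replaces the neutral diazo carbon by an anionic carbenoid that binds a boronic ester at low temperature. It sets out from 13 and 16, so step 5 is skipped.
- NaBH4 in MeOH reduces 16 to [3,4-bis(benzyloxy)-5-methoxyphenyl]methanol F1.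
- Diisopropylcarbamoyl chloride with NaH in THF converts this alcohol into 3,4-bis(benzyloxy)-5-methoxybenzyl N,N-diisopropylcarbamate F2.
- s-BuLi/TMEDA in Et2O at −78 °C lithiates the carbamate-bearing benzylic CH2. This position is dipole-stabilised and directed, so it should outrun attack at the OCH2Ph groups.
- Addition of 13 and warming trigger the 1,2-shift of C8 with retention and give the benzylic pinacol boronate F3 as a mixture of C7 epimers.
- TBAF·3H2O in toluene protodeboronates both epimers to the same CH2, and the route is rejoined at 20.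

Step 4. The bulky sparteine-bound carbenoid may be borylated slowly by the α-branched ester 10. Carbenoid decay, incomplete migration and loss of diastereocontrol would follow.
- The fallback sets out from 10 and changes the source of chirality from an in situ asymmetric deprotonation to a stereospecific tin–lithium exchange on a pre-purified reagent.
- Ethyl 2,4,6-triisopropylbenzoate F4 is made from the commercial acid with EtI and K2CO3.
- It is lithiated with s-BuLi/(+)-sparteine and trapped with Me3SnCl. The resulting (R)-1-(trimethylstannyl)ethyl 2,4,6-triisopropylbenzoate F5 is recrystallised to enantiopurity.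
- n-BuLi at −78 °C releases the diamine-free lithiated benzoate with retention. It should add faster to 10, and its benzoate leaving group should allow migration without a Lewis acid, coming back at 13.

Step 5. Hydrolysis of the hindered secondary pinacol ester may stay incomplete, and long exposure to periodate may oxidise the C–B bond.
- The fallback sets out from 13 and removes pinacol by fluoride displacement instead of oxidative cleavage.
- KHF2 in MeOH/H2O, with azeotropic removal of pinacol, gives the crystalline potassium [(2S,3R)-4-[4-(benzyloxy)-3,5-dimethoxyphenyl]-3-methylbutan-2-yl]trifluoroborate F6.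
- Silica gel in water, acting as a fluorophile, hydrolyses this salt and returns to the route at 14.

Further compounds
F1 | step 7 | [3,4-bis(benzyloxy)-5-methoxyphenyl]methanol | COc1cc(CO)cc(OCc2ccccc2)c1OCc1ccccc1
F2 | step 7 | 3,4-bis(benzyloxy)-5-methoxybenzyl N,N-diisopropylcarbamate | COc1cc(COC(=O)N(C(C)C)C(C)C)cc(OCc2ccccc2)c1OCc1ccccc1
F3 | step 7 | 2-[(2R,3R)-1-[3,4-bis(benzyloxy)-5-methoxyphenyl]-4-[4-(benzyloxy)-3,5-dimethoxyphenyl]-2,3-dimethylbutyl]-4,4,5,5-tetramethyl-1,3,2-dioxaborolane, both C1 epimers | COc1cc(C(B2OC(C)(C)C(C)(C)O2)[C@@H](C)[C@H](C)Cc2cc(OC)c(OCc3ccccc3)c(OC)c2)cc(OCc2ccccc2)c1OCc1ccccc1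
F4 | step 4 | ethyl 2,4,6-triisopropylbenzoate | CCOC(=O)c1c(C(C)C)cc(C(C)C)cc1C(C)C
F5 | step 4 | (R)-1-(trimethylstannyl)ethyl 2,4,6-triisopropylbenzoate | C[C@H](OC(=O)c1c(C(C)C)cc(C(C)C)cc1C(C)C)[Sn](C)(C)C
F6 | step 5 | potassium [(2S,3R)-4-[4-(benzyloxy)-3,5-dimethoxyphenyl]-3-methylbutan-2-yl]trifluoroborate | [K+].F[B-](F)(F)[C@@H](C)[C@H](C)Cc1cc(OC)c(OCc2ccccc2)c(OC)c1
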